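**Retrosynthetic overview**
1. Target 19 ⇐ global removal of three MOM ethers from diaryl ether 18.
2. 18 ⇐ Ullmann C–O union of ring A iodide 11 (3R side chain) with ring B phenol 17 (3S side chain). The iodide and the phenol oxygen are both installed by MOM-directed ortho-lithiation.
3. Each aryl–C(quaternary) bond ⇐ SN2′-type union of an aryl unit with a C15 farnesyl unit. Ring A uses the established copper-catalysed allylic substitution (aryl alane + farnesyl phosphate 2). Ring B uses a proposed enantioselective γ-selective Suzuki–Miyaura coupling (aryl bromide 13 + farnesylboronate 4).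
4. No ring is constructed: rings A and B are bought as 3-bromophenol and 4-bromocatechol. Order: ring A fragment, ring B fragment, ether union, deprotection.

Assumption: the SMILES is read literally, so ring A (monohydroxy ring) carries the 3R side chain and ring B (dihydroxy ring) the 3S side chain. The ligand antipode named in step 5 is the one assumed to give the stated configuration and is swapped for its mirror image if a pilot run shows the opposite sense. In step 8, the ligand antipode that leads to the 3S side chain is assigned by a pilot run.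

Ligands: (S,S)-Im = (4S,5S)-1-(2,6-diethylphenyl)-4,5-diphenyl-3-(2-sulfonatophenyl)-4,5-dihydroimidazolium zwitterion (carbene precursor). BI-DIME = 3-tert-butyl-4-(2,6-dimethoxyphenyl)-2,3-dihydro-1,3-benzoxaphosphole.

**Step 1**
Reactants: 1 (2E,6E)-farnesol
Product: 2 diethyl (2E,6E)-3,7,11-trimethyldodeca-2,6,10-trien-1-yl phosphate
Conditions: ClP(O)(OEt)2, Et3N, DMAP (cat.), CH2Cl2, 0 °C → rt
Reagents that add atoms: diethyl chlorophosphate, CCOP(=O)(Cl)OCC
Why: O-phosphorylation of a primary allylic alcohol under amine/DMAP catalysis leaves both (E)-alkenes untouched and forms no stereocenter.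

**Step 2**
Reactants: 1 (2E,6E)-farnesol
Product: 3 (2E,6E)-farnesyl acetate
Conditions: Ac2O, pyridine, DMAP (cat.), CH2Cl2, rt
Reagents that add atoms: acetic anhydride, CC(=O)OC(C)=O
Why: DMAP-catalysed O-acetylation of a primary alcohol is quantitative and does not touch the alkenes.

**Step 3**
Reactants: 3 (2E,6E)-farnesyl acetate
Product: 4 2-[(2E,6E)-3,7,11-trimethyldodeca-2,6,10-trien-1-yl]-4,4,5,5-tetramethyl-1,3,2-dioxaborolane
Conditions: B2pin2, Ni(cod)2 (5 mol %), PCy3 (10 mol %), EtOAc, rt
Reagents that add atoms: bis(pinacolato)diboron, CC1(C)OB(OC1(C)C)B1OC(C)(C)C(C)(C)O1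
Why: Miyaura-type allylic borylation; the π-allyl nickel formed by ionisation of the acetate is borylated at the unhindered primary terminus, which should keep the (2E) geometry (E/Z ratio checked by NMR before use).

**Step 4**
Reactants: 5 3-bromophenol
Product: 6 1-bromo-3-(methoxymethoxy)benzene
Conditions: MOMCl, i-Pr2NEt, CH2Cl2, 0 °C → rt
Reagents that add atoms: chloromethyl methyl ether, COCCl
Why: Williamson-type O-alkylation of the phenol with a reactive α-chloro ether gives the MOM acetal, which is stable to organolithiums and later directs ortho-lithiation.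

**Step 5**
Reactants: 6 1-bromo-3-(methoxymethoxy)benzene; 2 diethyl (2E,6E)-3,7,11-trimethyldodeca-2,6,10-trien-1-yl phosphate
Product: 9 1-(methoxymethoxy)-3-[(3R,6E)-3,7,11-trimethyldodeca-1,6,10-trien-3-yl]benzene, via 3-(methoxymethoxy)phenyllithium 7 (not isolated), via diethyl[3-(methoxymethoxy)phenyl]alane 8 (not isolated)
Conditions: n-BuLi, THF, –78 °C; Et2AlCl, –78 °C → rt; then 2, CuCl2·2H2O (2 mol %), (S,S)-Im (2.5 mol %), Ag2O (1.3 mol %), THF, –30 °C; sat. aq NH4Cl
Reagents that add atoms: n-butyllithium, [Li]CCCC (lithium of 7); diethylaluminium chloride, CC[Al](Cl)CC (diethylaluminium group of 8)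
Why: Copper-catalysed enantioselective allylic substitution (SN2′) of a trisubstituted allylic phosphate by an aryl(diethyl)alane, established for geranyl-type phosphates; the sulfonate-bridged carbene–copper complex transfers the aryl group to C3 anti to the leaving phosphate on one face of the (2E)-alkene, which sets the 3R quaternary center.

**Step 6**
Reactants: 9 1-(methoxymethoxy)-3-[(3R,6E)-3,7,11-trimethyldodeca-1,6,10-trien-3-yl]benzene
Product: 11 1-iodo-2-(methoxymethoxy)-4-[(3R,6E)-3,7,11-trimethyldodeca-1,6,10-trien-3-yl]benzene, via aryllithium 10 (not isolated)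
Conditions: n-BuLi, TMEDA, Et2O, 0 °C; ICH2CH2I, –78 °C → rt
Reagents that add atoms: n-butyllithium, [Li]CCCC (lithium of 10); 1,2-diiodoethane, ICCI
Why: Directed ortho-metalation; the MOM group directs lithiation to the ortho carbon para to the side chain because the other ortho site is blocked by the quaternary carbon, and iodinolysis with 1,2-diiodoethane avoids free iodine near the alkenes; the stereocenter is not involved.

**Step 7**
Reactants: 12 4-bromobenzene-1,2-diol
Product: 13 4-bromo-1,2-bis(methoxymethoxy)benzene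
Conditions: MOMCl (3 equiv), i-Pr2NEt (4 equiv), CH2Cl2, 0 °C → 40 °C
Reagents that add atoms: chloromethyl methyl ether, COCCl
Why: Twofold Williamson-type O-alkylation gives the bis-MOM catechol, which is stable to base and palladium and later directs ortho-lithiation.

**Step 8**
Reactants: 13 4-bromo-1,2-bis(methoxymethoxy)benzene; 4 2-[(2E,6E)-3,7,11-trimethyldodeca-2,6,10-trien-1-yl]-4,4,5,5-tetramethyl-1,3,2-dioxaborolane
Product: 14 1,2-bis(methoxymethoxy)-4-[(3S,6E)-3,7,11-trimethyldodeca-1,6,10-trien-3-yl]benzene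
Conditions: Pd2(dba)3 (1.5 mol %), the appropriate enantiomer of BI-DIME (6 mol %), aq K3PO4, THF, 40 °C
Reagents that add atoms: none
Why: Proposed new method: enantioselective γ-selective Suzuki–Miyaura allyl–aryl coupling. Oxidative addition of 13 to the zerovalent palladium–phosphine complex and bromide/hydroxide exchange give ArPd(OH)L*, which engages boronate 4 through a closed six-membered SE2′ transition state (Pd–O–B bridge) so that palladium bonds to the trisubstituted C3. The bulky P-stereogenic monophosphine is meant to force C–C reductive elimination from this tertiary σ-allyl before σ–π–σ slippage to the linear isomer or E/Z scrambling, and to choose the alkene face; the (2E) geometry of 4 fixes methyl versus chain, so one face gives 3S. The closest known reaction type is the racemic, ligand-controlled γ-selective Suzuki–Miyaura coupling of 3,3-disubstituted allylboronates (prenyl, geranyl) with aryl halides under bulky biarylphosphine–palladium catalysis, together with enantioselective palladium-catalysed allyl–allyl couplings that build quaternary centers; I am not aware of an enantioselective intermolecular allyl–aryl version.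

**Step 9**
Reactants: 14 1,2-bis(methoxymethoxy)-4-[(3S,6E)-3,7,11-trimethyldodeca-1,6,10-trien-3-yl]benzene
Product: 17 2,3-bis(methoxymethoxy)-5-[(3S,6E)-3,7,11-trimethyldodeca-1,6,10-trien-3-yl]phenol, via aryllithium 15 (not isolated), via lithium aryltrimethoxyborate 16 (not isolated)
Conditions: n-BuLi, TMEDA, THF, 0 °C; B(OMe)3, –78 °C → rt; aq NaOH, 30 % H2O2, 0 °C
Reagents that add atoms: n-butyllithium, [Li]CCCC (lithium of 15 and 16); trimethyl borate, COB(OC)OC (boron and methoxy groups of 16); hydrogen peroxide, OO (phenol oxygen of 17)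
Why: Directed ortho-metalation followed by borylation and oxidation; only the ortho C–H remote from the quaternary carbon is accessible, and alkaline peroxide oxidises the aryl–boron bond with retention of position without touching the unactivated alkenes or the stereocenter.

**Step 10**
Reactants: 11 1-iodo-2-(methoxymethoxy)-4-[(3R,6E)-3,7,11-trimethyldodeca-1,6,10-trien-3-yl]benzene; 17 2,3-bis(methoxymethoxy)-5-[(3S,6E)-3,7,11-trimethyldodeca-1,6,10-trien-3-yl]phenol
Product: 18 1,2-bis(methoxymethoxy)-3-{2-(methoxymethoxy)-4-[(3R,6E)-3,7,11-trimethyldodeca-1,6,10-trien-3-yl]phenoxy}-5-[(3S,6E)-3,7,11-trimethyldodeca-1,6,10-trien-3-yl]benzene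
Conditions: CuI (10 mol %), picolinic acid (20 mol %), K3PO4, DMSO, 90 °C
Reagents that add atoms: none
Why: Ullmann-type diaryl ether synthesis; the picolinate–copper catalyst couples ortho-substituted aryl iodides with hindered phenols under mild base that MOM ethers, isolated alkenes and the two quaternary centers tolerate.

**Step 11**
Reactants: 18 1,2-bis(methoxymethoxy)-3-{2-(methoxymethoxy)-4-[(3R,6E)-3,7,11-trimethyldodeca-1,6,10-trien-3-yl]phenoxy}-5-[(3S,6E)-3,7,11-trimethyldodeca-1,6,10-trien-3-yl]benzene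
Product: 19 3-{2-hydroxy-4-[(3R,6E)-3,7,11-trimethyldodeca-1,6,10-trien-3-yl]phenoxy}-5-[(3S,6E)-3,7,11-trimethyldodeca-1,6,10-trien-3-yl]benzene-1,2-diol
Conditions: 2 M HCl in MeOH/THF (1:1), degassed, rt → 40 °C
Reagents that add atoms: none
Why: Acid-catalysed transacetalisation of aryl MOM ethers to methanol is fast under dilute acid, where the isolated trisubstituted alkenes are not protonated appreciably; the stereocenters are untouched.

**Compound list**
1 | (2E,6E)-farnesol | OC/C=C(\C)CC/C=C(\C)CCC=C(C)C | starting material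
2 | diethyl (2E,6E)-3,7,11-trimethyldodeca-2,6,10-trien-1-yl phosphate | CCOP(=O)(OCC)OC/C=C(\C)CC/C=C(\C)CCC=C(C)C | intermediate
3 | (2E,6E)-farnesyl acetate | CC(=O)OC/C=C(\C)CC/C=C(\C)CCC=C(C)C | intermediate
4 | 2-[(2E,6E)-3,7,11-trimethyldodeca-2,6,10-trien-1-yl]-4,4,5,5-tetramethyl-1,3,2-dioxaborolane | CC1(C)OB(C/C=C(\C)CC/C=C(\C)CCC=C(C)C)OC1(C)C | intermediate
5 | 3-bromophenol | Oc1cccc(Br)c1 | starting material
6 | 1-bromo-3-(methoxymethoxy)benzene | COCOc1cccc(Br)c1 | intermediate
7 | 3-(methoxymethoxy)phenyllithium | [Li]c1cccc(OCOC)c1 | intermediate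
8 | diethyl[3-(methoxymethoxy)phenyl]alane | CC[Al](CC)c1cccc(OCOC)c1 | intermediate
9 | 1-(methoxymethoxy)-3-[(3R,6E)-3,7,11-trimethyldodeca-1,6,10-trien-3-yl]benzene | C=C[C@@](C)(CC/C=C(\C)CCC=C(C)C)c1cccc(OCOC)c1 | intermediate
10 | {2-(methoxymethoxy)-4-[(3R,6E)-3,7,11-trimethyldodeca-1,6,10-trien-3-yl]phenyl}lithium | C=C[C@@](C)(CC/C=C(\C)CCC=C(C)C)c1ccc([Li])c(OCOC)c1 | intermediate
11 | 1-iodo-2-(methoxymethoxy)-4-[(3R,6E)-3,7,11-trimethyldodeca-1,6,10-trien-3-yl]benzene | C=C[C@@](C)(CC/C=C(\C)CCC=C(C)C)c1ccc(I)c(OCOC)c1 | intermediate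
12 | 4-bromobenzene-1,2-diol (4-bromocatechol) | Oc1ccc(Br)cc1O | starting material
13 | 4-bromo-1,2-bis(methoxymethoxy)benzene | COCOc1ccc(Br)cc1OCOC | intermediate
14 | 1,2-bis(methoxymethoxy)-4-[(3S,6E)-3,7,11-trimethyldodeca-1,6,10-trien-3-yl]benzene | C=C[C@](C)(CC/C=C(\C)CCC=C(C)C)c1ccc(OCOC)c(OCOC)c1 | intermediate
15 | {2,3-bis(methoxymethoxy)-5-[(3S,6E)-3,7,11-trimethyldodeca-1,6,10-trien-3-yl]phenyl}lithium | C=C[C@](C)(CC/C=C(\C)CCC=C(C)C)c1cc([Li])c(OCOC)c(OCOC)c1 | intermediate
16 | lithium trimethoxy{2,3-bis(methoxymethoxy)-5-[(3S,6E)-3,7,11-trimethyldodeca-1,6,10-trien-3-yl]phenyl}borate | [Li+].C=C[C@](C)(CC/C=C(\C)CCC=C(C)C)c1cc([B-](OC)(OC)OC)c(OCOC)c(OCOC)c1 | intermediate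
17 | 2,3-bis(methoxymethoxy)-5-[(3S,6E)-3,7,11-trimethyldodeca-1,6,10-trien-3-yl]phenol | C=C[C@](C)(CC/C=C(\C)CCC=C(C)C)c1cc(O)c(OCOC)c(OCOC)c1 | intermediate
18 | 1,2-bis(methoxymethoxy)-3-{2-(methoxymethoxy)-4-[(3R,6E)-3,7,11-trimethyldodeca-1,6,10-trien-3-yl]phenoxy}-5-[(3S,6E)-3,7,11-trimethyldodeca-1,6,10-trien-3-yl]benzene | C=C[C@@](C)(CC/C=C(\C)CCC=C(C)C)c1ccc(Oc2cc([C@](C)(C=C)CC/C=C(\C)CCC=C(C)C)cc(OCOC)c2OCOC)c(OCOC)c1 | intermediate
19 | 3-{2-hydroxy-4-[(3R,6E)-3,7,11-trimethyldodeca-1,6,10-trien-3-yl]phenoxy}-5-[(3S,6E)-3,7,11-trimethyldodeca-1,6,10-trien-3-yl]benzene-1,2-diol (CNP0230356.1) | C=C[C@@](C)(CC/C=C(\C)CCC=C(C)C)c1ccc(Oc2cc([C@](C)(C=C)CC/C=C(\C)CCC=C(C)C)cc(O)c2O)c(O)c1 | target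

**Step count and risk**
Total step count: 11. Longest linear sequence: 6 steps (1 → 3 → 4 → 14 → 17 → 18 → 19; steps 2, 3, 8, 9, 10, 11).

The three steps most likely to fail:

Step 8 (the proposed new coupling). It may give the linear farnesyl arene, low enantioselectivity through σ–π–σ equilibration, or protodeboronation of 4. The fallback uses known chemistry, sets out from bromide 13 and comes back at 14. Bromine–lithium exchange (n-BuLi, THF, –78 °C) gives 3,4-bis(methoxymethoxy)phenyllithium F1, and Et2AlCl converts it into diethyl[3,4-bis(methoxymethoxy)phenyl]alane F2. F2 is then added to phosphate 2 with CuCl2·2H2O and the mirror-image ligand (R,R)-Im (Ag2O) at –30 °C, exactly as in step 5, to give 14 by copper-catalysed enantioselective allylic substitution.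

Step 10 (Ullmann etherification). Both partners carry an ortho MOM ether and are very lipophilic, so conversion may stall or the iodide may be reduced. The fallback sets out from 9 and comes back at 18, replacing the halide coupling by an oxidative boron coupling at room temperature. Lithiation as in step 6 gives aryllithium 10, which is quenched with B(Oi-Pr)3 to lithium triisopropoxy{2-(methoxymethoxy)-4-[(3R,6E)-3,7,11-trimethyldodeca-1,6,10-trien-3-yl]phenyl}borate F3. Aqueous work-up hydrolyses it to {2-(methoxymethoxy)-4-[(3R,6E)-3,7,11-trimethyldodeca-1,6,10-trien-3-yl]phenyl}boronic acid F4. Chan–Lam–Evans coupling of F4 with phenol 17 (Cu(OAc)2, pyridine, 4 Å molecular sieves, CH2Cl2, air, rt) gives 18.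

Step 11 (global deprotection). Protic acid may hydrate or cyclise the trisubstituted alkenes, and the free catechol is air-sensitive. The fallback sets out from 18 and comes back at 19 without protic acid. TMSOTf with 2,2′-bipyridyl (CH2Cl2, 0 °C) exchanges the three aryl MOM ethers for silyl ethers, giving 1,2-bis(trimethylsilyloxy)-3-{2-(trimethylsilyloxy)-4-[(3R,6E)-3,7,11-trimethyldodeca-1,6,10-trien-3-yl]phenoxy}-5-[(3S,6E)-3,7,11-trimethyldodeca-1,6,10-trien-3-yl]benzene F5. Water (or K2CO3 in MeOH, rt, under argon) then cleaves F5 to 19.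

**Further compounds**
F1 | step 8 | 3,4-bis(methoxymethoxy)phenyllithium | [Li]c1ccc(OCOC)c(OCOC)c1
F2 | step 8 | diethyl[3,4-bis(methoxymethoxy)phenyl]alane | CC[Al](CC)c1ccc(OCOC)c(OCOC)c1
F3 | step 10 | lithium triisopropoxy{2-(methoxymethoxy)-4-[(3R,6E)-3,7,11-trimethyldodeca-1,6,10-trien-3-yl]phenyl}borate | [Li+].C=C[C@@](C)(CC/C=C(\C)CCC=C(C)C)c1ccc([B-](OC(C)C)(OC(C)C)OC(C)C)c(OCOC)c1
F4 | step 10 | {2-(methoxymethoxy)-4-[(3R,6E)-3,7,11-trimethyldodeca-1,6,10-trien-3-yl]phenyl}boronic acid | C=C[C@@](C)(CC/C=C(\C)CCC=C(C)C)c1ccc(B(O)O)c(OCOC)c1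
F5 | step 11 | 1,2-bis(trimethylsilyloxy)-3-{2-(trimethylsilyloxy)-4-[(3R,6E)-3,7,11-trimethyldodeca-1,6,10-trien-3-yl]phenoxy}-5-[(3S,6E)-3,7,11-trimethyldodeca-1,6,10-trien-3-yl]benzene | C=C[C@@](C)(CC/C=C(\C)CCC=C(C)C)c1ccc(Oc2cc([C@](C)(C=C)CC/C=C(\C)CCC=C(C)C)cc(O[Si](C)(C)C)c2O[Si](C)(C)C)c(O[Si](C)(C)C)c1
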